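The route cuts C2–C3 of the five-membered ring (C1–OAc, C2H2, C3(OH)(i-Pr), C4H, C10–CH3), where the C1–O and C3–O bonds flank the C2 methylene. One bought carbinol centre (C5) sets C4 and the quaternary C10, and so the trans ring fusion, in a dianionic Ireland–Claisen rearrangement. Metathesis then closes the seven-membered ring. Iodolactonisation builds the five-membered ring as its oxa analogue and sets C1. In the key step, iodine–lithium exchange reverses the polarity of C2 in a keto iodohydrin, and the carbanion adds to the C3 isopropyl ketone. This joins two electrophilic carbons, closes the carbocycle and sets C3. The precursor is a trans-disubstituted cycloheptene.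

Key step: step 10

Remark: the locants are those of the target skeleton. The five-membered ring is C1–C2–C3–C4–C10 and the seven-membered ring is C4–C5(O-aroyl)–C6H2–C7(CH3)=C8H–C9H2–C10. β is the face of the C10 methyl group and α the opposite face. Compounds 1, 4 and 20 are taken as commercial.

Step 1
Reactants: 1 pent-1-en-4-yne
Product: 3 (2E)-3-methylhexa-2,5-dien-1-ol, via alkenylalane 2 (not isolated)
Conditions: Me3Al, Cp2ZrCl2 (20 mol%), CH2Cl2, 0 → 23 °C; n-BuLi, THF/hexane, −78 °C; (CH2O)n, → 23 °C; aq. HCl
Reagents that add atoms: trimethylaluminium C[Al](C)C; paraformaldehyde (as formaldehyde) C=O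
Why: Negishi zirconium-catalysed carboalumination adds CH3 and Al syn across the terminal alkyne only, and the derived alanate is hydroxymethylated with retention, which fixes the E geometry that later encodes C10.

Step 2
Reactants: 4 ethyl (3R)-4-chloro-3-hydroxybutanoate
Product: 5 ethyl [(2R)-oxiran-2-yl]acetate
Conditions: Ag2O, 1,2-dimethoxyethane, 60 °C
Reagents that add atoms: none
Why: Silver-assisted intramolecular Williamson closure (3-exo-tet) works without free base, so E1cB opening to the 4-hydroxycrotonate is avoided and the C–O stereocentre is untouched.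

Step 3
Reactants: 5 ethyl [(2R)-oxiran-2-yl]acetate
Product: 6 ethyl (3S)-3-hydroxy-5-methylhex-5-enoate
Conditions: isopropenylmagnesium bromide, CuI (10 mol%), THF, −40 °C; aq. NH4Cl
Reagents that add atoms: isopropenylmagnesium bromide CC(=C)[Mg]Br
Why: Copper-catalysed Grignard opening of the terminal epoxide (SN2 at the CH2) should outrun attack on the ester at low temperature and leaves the carbinol centre (the future C5) unchanged.

Step 4
Reactants: 6 ethyl (3S)-3-hydroxy-5-methylhex-5-enoate; 3 (2E)-3-methylhexa-2,5-dien-1-ol
Product: 7 (2E)-3-methylhexa-2,5-dien-1-yl (3S)-3-hydroxy-5-methylhex-5-enoate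
Conditions: Bu2(NCS)SnOSnBu2(OH) (5 mol%), toluene, reflux (removal of EtOH)
Reagents that add atoms: none
Why: Neutral distannoxane-catalysed transesterification exchanges ethanol for the primary allylic alcohol without dehydrating or racemising the β-hydroxy ester.

Step 5
Reactants: 7 (2E)-3-methylhexa-2,5-dien-1-yl (3S)-3-hydroxy-5-methylhex-5-enoate
Product: 9 (2S,3S)-3-ethenyl-2-[(1S)-1-hydroxy-3-methylbut-3-en-1-yl]-3-methylhex-5-enoic acid, via dilithio enolate 8 (not isolated)
Conditions: LDA (2.3 equiv), THF, −78 → 40 °C; aq. HCl
Reagents that add atoms: none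
Why: In this dianionic Ireland–Claisen rearrangement the lithium-chelated enolate (enolate oxygen cis to C5) should react through a chair on the face anti to the C6 chain (Fráter–Seebach sense), so C5 sets C4 (anti) and the E-alkene sets the quaternary C10 in the same event.

Step 6
Reactants: 9 hydroxy acid
Product: 11 (2S,3S)-2-[(1S)-1-[(tert-butyldimethylsilyl)oxy]-3-methylbut-3-en-1-yl]-3-ethenyl-3-methylhex-5-enoic acid, via bis-silyl derivative 10 (not isolated)
Conditions: TBSOTf (2.3 equiv), 2,6-lutidine, CH2Cl2, 0 °C; then AcOH/THF/H2O, 23 °C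
Reagents that add atoms: tert-butyldimethylsilyl triflate CC(C)(C)[Si](C)(C)OS(=O)(=O)C(F)(F)F
Why: Exhaustive silylation followed by selective hydrolysis of the labile silyl ester masks C5–OH, which would otherwise compete as a nucleophile in step 8 and as an acid in steps 9 and 10.

Step 7
Reactants: 11 silyl ether acid
Product: 12 2-[(tert-butyldimethylsilyl)oxy]-7-ethenyl-4,7-dimethylcyclohept-4-ene-1-carboxylic acid (C4 β-CO2H, C5 α-OTBS, C10 β-CH3 and α-vinyl)
Conditions: second-generation Grubbs catalyst (5 mol%), CH2Cl2 (5 mM), 40 °C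
Reagents that add atoms: none
Why: Ring-closing metathesis initiates at the unhindered allyl group and can close only onto the methallyl group (seven-membered ring, trisubstituted C7=C8), because closure onto the neopentyl vinyl group would give a cyclobutene.

Step 8
Reactants: 12 cycloheptene acid
Product: 13 trans-fused iodolactone (γ-lactone C3(=O)–O–C1 on C4/C10; CH2I on C1 β, quasi-equatorial)
Conditions: I2, NaHCO3, MeCN, 0 °C, dark
Reagents that add atoms: iodine II
Why: In this 5-exo-trig iodolactonisation, reversible iodonium formation is funnelled by the neighbouring C3 carboxylate to the vinyl group (capture at C7=C8 would need a bridged lactone), and attack on the rotamer whose C1=C2 bond eclipses C10–CH3 places CH2I quasi-equatorial, which is the C1–O configuration that ends up α.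

Step 9
Reactants: 13 iodolactone
Product: 14 keto iodohydrin (C4 β-isobutyryl; C10 α-CH(OH)CH2I; C5 α-OTBS)
Conditions: i-PrMgCl, LaCl3·2LiCl, THF, −40 → −10 °C; aq. NH4Cl
Reagents that add atoms: isopropylmagnesium chloride CC(C)[Mg]Cl
Why: Acyl addition of the lanthanum-modified Grignard reagent (low basicity, little β-hydride transfer) opens the lactone, the doubly branched ketone resists a second addition, and the cold magnesium alkoxide should not yet displace iodide.

Step 10
Reactants: 14 keto iodohydrin
Product: 17 bicyclic 1α,3β-diol 5α-TBS ether (3α-isopropyl, 4α-H, 10β-CH3), via lithium alkoxide 15 (not isolated), via beta-lithioalkoxide 16 (not isolated)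
Conditions: MeLi (1.0 equiv), Et2O/pentane, −78 °C; t-BuLi (2.1 equiv), −100 → −78 °C; aq. NH4Cl
Reagents that add atoms: none
Why: MeLi first takes the O–H proton (15); t-BuLi then exchanges iodine for lithium through an iodine ate complex far faster than it adds to or enolises the doubly branched ketone, the second equivalent consuming the t-BuI formed, and the β-lithioalkoxide 16, which does not lose Li2O at this temperature, adds to the C3 carbonyl. The closest known reaction type is the halogen–lithium-exchange-initiated cyclisation of ω-iodo ketones (an intramolecular Barbier-type addition), run here with a β-lithioalkoxide of the kind known from reductive lithiation of epoxides. The five-membered ring closes 5-exo-trig by attack of an sp3 carbanion on an exocyclic C=O, free of the orbital misalignment of the alternative 5-(enolendo) aldol closure. The only new stereocentre, C3, is controlled by the trans-fused ring being formed: the site 1,3-syn to the β C10 methyl group accepts only oxygen, so isopropyl goes quasi-equatorial (α) and O–Li goes β. Because no enolate is formed, C4 cannot epimerise and the C5 silyloxy group cannot be eliminated, while C1, C5 and C10 are spectators. The step needs exchange to beat carbonyl attack, α-deprotonation and epoxide closure of 15, which the very low temperature, the hindered ketone and the tight lithium alkoxide should secure.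

Step 11
Reactants: 17 diol
Product: 18 1α-acetate of 17
Conditions: Ac2O, DMAP (cat.), pyridine, CH2Cl2, 23 °C
Reagents that add atoms: acetic anhydride CC(=O)OC(C)=O
Why: Nucleophile-catalysed acylation takes the secondary C1 hydroxyl, whereas the tertiary C3 hydroxyl next to isopropyl is too hindered to react.

Step 12
Reactants: 18 acetate silyl ether
Product: 19 1α-acetoxy-3β,5α-diol
Conditions: HF·pyridine, THF/pyridine, 0 → 23 °C
Reagents that add atoms: none
Why: Buffered fluoride desilylation frees C5–OH without touching the acetate, the tertiary alcohol or the trisubstituted alkene.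

Step 13
Reactants: 19 1α-acetoxy-3β,5α-diol; 20 4-[(tert-butyldimethylsilyl)oxy]benzoic acid
Product: 21 O-silylated target (5α-[4-(TBSO)benzoate])
Conditions: DCC, DMAP, CH2Cl2, 40 °C
Reagents that add atoms: none
Why: Steglich esterification with retention at C5 acylates the only secondary hydroxyl left, and the silyl group keeps the phenol from self-acylation.

Step 14
Reactants: 21 O-silylated target
Product: 22 target (1α-acetoxy-3β-hydroxy-5α-(4-hydroxybenzoyloxy) compound)
Conditions: TBAF, AcOH (1.1 equiv each), THF, 0 °C
Reagents that add atoms: none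
Why: An aryl silyl ether is cleaved by buffered fluoride within minutes at 0 °C, under conditions that leave both esters and all five stereocentres untouched.

Compound list
1 | pent-1-en-4-yne | C=CCC#C | starting material
2 | dimethyl[(1E)-2-methylpenta-1,4-dien-1-yl]alane | C=CC/C(C)=C/[Al](C)C | intermediate
3 | (2E)-3-methylhexa-2,5-dien-1-ol | C=CC/C(C)=C/CO | intermediate
4 | ethyl (3R)-4-chloro-3-hydroxybutanoate | CCOC(=O)C[C@@H](O)CCl | starting material
5 | ethyl [(2R)-oxiran-2-yl]acetate | CCOC(=O)C[C@@H]1CO1 | intermediate
6 | ethyl (3S)-3-hydroxy-5-methylhex-5-enoate | CCOC(=O)C[C@@H](O)CC(C)=C | intermediate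
7 | (2E)-3-methylhexa-2,5-dien-1-yl (3S)-3-hydroxy-5-methylhex-5-enoate | C=CC/C(C)=C/COC(=O)C[C@@H](O)CC(C)=C | intermediate
8 | chelated dilithio ester enolate of 7 (enolate oxygen cis to C5) | C=CC/C(C)=C/CO/C(O[Li])=C/[C@@H](O[Li])CC(C)=C | intermediate
9 | (2S,3S)-3-ethenyl-2-[(1S)-1-hydroxy-3-methylbut-3-en-1-yl]-3-methylhex-5-enoic acid | C=C[C@](C)(CC=C)[C@@H]([C@H](CC(C)=C)O)C(=O)O | intermediate
10 | TBS ether TBS ester of 9 | C=C[C@](C)(CC=C)[C@@H]([C@H](CC(C)=C)O[Si](C)(C)C(C)(C)C)C(=O)O[Si](C)(C)C(C)(C)C | intermediate
11 | TBS ether of 9 (free acid) | C=C[C@](C)(CC=C)[C@@H]([C@H](CC(C)=C)O[Si](C)(C)C(C)(C)C)C(=O)O | intermediate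
12 | cycloheptene acid (C4 β-CO2H, C5 α-OTBS, C10 β-CH3, α-vinyl) | C=C[C@]1(C)CC=C(C)C[C@H](O[Si](C)(C)C(C)(C)C)[C@H]1C(=O)O | intermediate
13 | trans-fused iodolactone (CH2I on C1 β) | O=C1O[C@@H](CI)[C@]2(C)CC=C(C)C[C@H](O[Si](C)(C)C(C)(C)C)[C@@H]12 | intermediate
14 | keto iodohydrin | O[C@@H](CI)[C@]1(C)CC=C(C)C[C@H](O[Si](C)(C)C(C)(C)C)[C@H]1C(=O)C(C)C | intermediate
15 | lithium alkoxide of 14 | [Li]O[C@@H](CI)[C@]1(C)CC=C(C)C[C@H](O[Si](C)(C)C(C)(C)C)[C@H]1C(=O)C(C)C | intermediate
16 | C2-lithio O1-lithium alkoxide (β-lithioalkoxide) | [Li]O[C@@H](C[Li])[C@]1(C)CC=C(C)C[C@H](O[Si](C)(C)C(C)(C)C)[C@H]1C(=O)C(C)C | intermediate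
17 | bicyclic 1α,3β-diol 5α-TBS ether | O[C@H]1C[C@@](O)(C(C)C)[C@@H]2[C@@H](O[Si](C)(C)C(C)(C)C)CC(C)=CC[C@@]12C | intermediate
18 | 1α-acetate of 17 | CC(=O)O[C@H]1C[C@@](O)(C(C)C)[C@@H]2[C@@H](O[Si](C)(C)C(C)(C)C)CC(C)=CC[C@@]12C | intermediate
19 | 1α-acetoxy-3β,5α-diol | CC(=O)O[C@H]1C[C@@](O)(C(C)C)[C@@H]2[C@@H](O)CC(C)=CC[C@@]12C | intermediate
20 | 4-[(tert-butyldimethylsilyl)oxy]benzoic acid | CC(C)(C)[Si](C)(C)Oc1ccc(cc1)C(=O)O | starting material
21 | O-silylated target | CC(=O)O[C@H]1C[C@@](O)(C(C)C)[C@@H]2[C@@H](OC(=O)c3ccc(O[Si](C)(C)C(C)(C)C)cc3)CC(C)=CC[C@@]12C | intermediate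
22 | target CNP0275279.1 | CC(=O)O[C@H]1C[C@@](O)(C(C)C)[C@@H]2[C@@H](OC(=O)c3ccc(O)cc3)CC(C)=CC[C@@]12C | target

Total step count: 14. Longest linear sequence: 13 steps (steps 2–14, from 4).

The three steps most likely to fail:

**Step 10.**
- What may go wrong: t-BuLi may attack or deprotonate the ketone before exchange, the alkoxide may close onto CH2I to give an epoxide, or the β-lithioalkoxide may lose lithium oxide before it cyclises.
- Fallback: set out from 14 and return at 17.
- Dess–Martin periodinane (CH2Cl2, 0 °C) oxidises C1–OH to the α-iodo ketone F1.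
- SmI2 (2 equiv, THF, −78 °C) then cleaves the C–I bond to a samarium enolate, which closes in an intramolecular Reformatsky-type aldol addition to the β-hydroxy ketone F2.
- An Evans–Saksena reduction with Me4NBH(OAc)3 (MeCN/AcOH, −20 °C) delivers hydride from the β face under direction of the C3 hydroxyl and gives 17.
- Because C1 is erased and reset, this sequence would also repair poor facial selectivity in step 8.

**Step 5.**
- What may go wrong: the rearrangement to a quaternary centre may be slow enough for the dianion to decay by retro-aldol cleavage or elimination, or chelate control of the enolate face may erode on warming.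

**Step 9.**
- What may go wrong: the lactone may be enolised (epimerisation at C4), reduced by β-hydride transfer, or left unattacked while the released alkoxide displaces iodide.
- Fallback: set out from 13 and return at 14.
- Aminolysis with Me(MeO)NH·HCl/Me3Al (CH2Cl2, 0 °C) opens the lactone to the hydroxy Weinreb amide F3.
- Its chelated tetrahedral adduct with excess i-PrMgCl (THF, −20 °C) collapses only on work-up and gives 14.

Further compounds
F1 | step 10 | α-iodo ketone (C1=O, C2H2I; C4 β-isobutyryl) | O=C(CI)[C@]1(C)CC=C(C)C[C@H](O[Si](C)(C)C(C)(C)C)[C@H]1C(=O)C(C)C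
F2 | step 10 | bicyclic β-hydroxy ketone (C1=O, 3β-OH, 3α-isopropyl, 5α-OTBS) | O=C1C[C@@](O)(C(C)C)[C@@H]2[C@@H](O[Si](C)(C)C(C)(C)C)CC(C)=CC[C@@]12C
F3 | step 9 | hydroxy Weinreb amide (iodohydrin retained) | O[C@@H](CI)[C@]1(C)CC=C(C)C[C@H](O[Si](C)(C)C(C)(C)C)[C@H]1C(=O)N(C)OC
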